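A direct plan would form the bicyclo[3.1.1]heptane at the outset by an intramolecular ketene–alkene [2+2] cycloaddition to the cyclobutanone A1, hang the C11 and C3 arms on it and close the seven-membered ring last.
It would spend about ten operations on the C6 carbonyl of A1 alone (Reformatsky addition, xanthate formation and tin hydride removal of the tertiary hydroxyl, lactone opening, redox adjustment) to gain one C–C bond and one hydrogen.
It would leave the face of the ketene cycloaddition, and with it the relation of C5 and C7 to C10, to a single remote methyl group.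
It would close ring A by a SmI2 (divalent samarium) pinacol coupling of the keto-dialdehyde A2 made by triple ozonolysis: a seven-membered ring and two stereocentres in one step on an unstable intermediate, at the point where material is most precious.

**Plan of the new route**
The esters come off first; O2 and O3 are traced to a C2=C3 alkene, the C10 methyl to a cuprate addition, and the cyclobutane bond C6–C7 is cut last.
That bond joins C7, the α-carbon of the C8 ketone, to the ring A carbon C6, which lies 1,4 to it across the C4–C5 bond shared by ring A and the six-membered ring C4–C5–C10–C9–C8–C7; the α′-enolate of a cis-fused cyclohexenone–cycloheptene can therefore displace a C6 sulfonate and close the four-membered ring.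
Ring A is cut at C2=C3 (metathesis) and C6–C11 (aldol); the six-membered ring with C4 and C5 comes from a Diels–Alder reaction of a menthol-derived butenolide.
Ring order: six-membered ring, ring A, cyclobutane.
C6 never carries a carbonyl that must be deleted (its aldol oxygen is the leaving group); every centre except C1 is relayed from the one bought acetal carbon; ring A is closed early on robust material, so no late pinacol closure occurs.

Key step: step 14

Atom labels as in the target: ring A is C1(O)–C2(O)–C3(O)–C4(Me)–C5–C6–C11(Me2); the cyclobutane is C4–C5–C6–C7; the second ring is C5–C6–C7–C8(=O)–C9–C10(Me).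
Assumption: the 4-methyl analogue of the 5-(menthyloxy)furanone is taken to behave like the parent compound, so that the (5S)-acetal of (+)-menthol can be obtained pure by crystallisation with acid-catalysed epimerisation of the mother liquor.

Step 1
Reactants: 1 5-hydroxy-4-methylfuran-2(5H)-one; 2 (+)-menthol, (1S,2R,5S)-5-methyl-2-(propan-2-yl)cyclohexan-1-ol
Product: 3 (5S)-4-methyl-5-[(1S,2R,5S)-menthyloxy]furan-2(5H)-one
Conditions: p-TsOH (cat.), toluene, reflux, Dean–Stark; crystallisation from hexane, mother liquor re-equilibrated with acid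
Reagents that add atoms: (+)-menthol, C[C@H]1CC[C@@H]([C@H](C1)O)C(C)C
Why: Acid-catalysed acetalisation of the lactol with a secondary alcohol is routine, the two acetal epimers interconvert through the oxocarbenium ion, and crystallisation should deliver the (5S)-epimer, whose acetal carbon (the future C3) is the only stereocentre that is bought.

Step 2
Reactants: 4 but-3-en-2-one; 5 triisopropylsilyl trifluoromethanesulfonate
Product: 6 2-(triisopropylsilyloxy)buta-1,3-diene
Conditions: Et3N, Et2O, 0 °C to rt
Reagents that add atoms: triisopropylsilyl trifluoromethanesulfonate, CC(C)[Si](OS(=O)(=O)C(F)(F)F)(C(C)C)C(C)C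
Why: Soft enolisation of the methyl ketone with a silyl triflate and an amine gives the 2-silyloxydiene, and the triisopropylsilyl group is chosen because its enol ether must survive nine later steps.

Step 3
Reactants: 3 menthyloxy butenolide; 6 2-(triisopropylsilyloxy)buta-1,3-diene
Product: 7 cis-fused lactone acetal (C4 methyl; C8 triisopropylsilyl enol ether with C8=C9)
Conditions: toluene, 2,6-di-tert-butyl-4-methylphenol (cat.), 140 °C, sealed vessel
Reagents that add atoms: 2-(triisopropylsilyloxy)buta-1,3-diene, C=CC(=C)O[Si](C(C)C)(C(C)C)C(C)C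
Why: In this Diels–Alder reaction the nucleophilic CH2 terminus of the 2-silyloxydiene (C7) bonds to the β-carbon of the butenolide (C4) and the other terminus (C10) to the α-carbon (C5); the diene adds to the face opposite the menthyloxy group and cis fusion is inherent, so the quaternary C4 and C5 are set from the acetal carbon.

Step 4
Reactants: 7 lactone acetal; 8 N,O-dimethylhydroxylamine
Product: 10 C3 aldehyde C6 Weinreb amide (formyl and amide cis on the cyclohexene), via menthyl hemiacetal 9 (not isolated)
Conditions: Me3Al, CH2Cl2, 0 °C to rt; aq. KNaC4H4O6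
Reagents that add atoms: N,O-dimethylhydroxylamine, CNOC
Why: Weinreb aminolysis with the aluminium amide opens the lactone at C6, and the hemiacetal 9 that is left on C3 loses menthol on work-up, so the two carbonyl carbons of the butenolide emerge differentiated as a non-enolisable aldehyde (C3) and an amide (C6).

Step 5
Reactants: 10 aldehyde amide; 11 methyltriphenylphosphonium bromide
Product: 12 C3 vinyl C6 Weinreb amide
Conditions: KN(SiMe3)2, THF, 0 °C; then 10, −78 to 0 °C
Reagents that add atoms: methyltriphenylphosphonium bromide, C[P+](c1ccccc1)(c1ccccc1)c1ccccc1.[Br-]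
Why: Wittig methylenation is far faster at the aldehyde than at the Weinreb amide and stores C3 as the vinyl group needed for ring A.

Step 6
Reactants: 12 vinyl Weinreb amide
Product: 13 C6 aldehyde (formyl and vinyl cis)
Conditions: iBu2AlH, THF, −78 °C; aq. KNaC4H4O6; used at once
Reagents that add atoms: none
Why: Hydride reduction of a Weinreb amide stops at the aldehyde because the aluminium chelate holds until work-up, and immediate use guards the C5 stereocentre next to the new aldehyde.

Step 7
Reactants: 14 4-methylpent-1-en-3-one; 15 trimethylsilyl trifluoromethanesulfonate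
Product: 16 4-methyl-3-(trimethylsilyloxy)penta-1,3-diene
Conditions: Et3N, Et2O, 0 °C
Reagents that add atoms: trimethylsilyl trifluoromethanesulfonate, C[Si](C)(C)OS(=O)(=O)C(F)(F)F
Why: The ketone has a single enolisable hydrogen (the isopropyl CH), so soft enolisation can give only the tetrasubstituted enol silane that carries C11, its two methyls, C1 and C2.

Step 8
Reactants: 13 C6 aldehyde; 16 4-methyl-3-(trimethylsilyloxy)penta-1,3-diene
Product: 17 (6S)-β-hydroxy vinyl ketone (C6 carbinol; C11 gem-dimethyl; C1 ketone; C2 vinyl)
Conditions: 16 (2 equiv), BF3·OEt2, CH2Cl2, −78 °C; aq. NaHCO3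
Reagents that add atoms: 4-methyl-3-(trimethylsilyloxy)penta-1,3-diene, C=CC(O[Si](C)(C)C)=C(C)C
Why: In this Mukaiyama aldol addition under non-chelating conditions the Felkin–Anh model applies, with the quaternary C4 anti to the incoming enol silane, which should set C6 so that its oxygen lies on the face of C5–H, the face away from C7; the hindered triisopropylsilyl enol ether in the ring should not compete with the excess of the trimethylsilyl enol ether.

Step 9
Reactants: 17 β-hydroxy vinyl ketone; 18 methanesulfonyl chloride
Product: 19 C6 methanesulfonate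
Conditions: Et3N, CH2Cl2, −20 to 0 °C
Reagents that add atoms: methanesulfonyl chloride, CS(=O)(=O)Cl
Why: Mesylation through the sulfene reaches even this hindered secondary alcohol, installs the later leaving group, and removes the free hydroxyl before it can add to the vinyl ketone or undergo retro-aldol cleavage; elimination is impossible because C11 bears no hydrogen.

Step 10
Reactants: 19 mesylate diene
Product: 20 cis-fused bicyclic enone (ring A closed; C1 ketone; C2=C3)
Conditions: (H2IMes)(PCy3)Cl2Ru=CHPh (second-generation Grubbs catalyst, 5 mol %), toluene, 80 °C, 0.002 M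
Reagents that add atoms: none
Why: Ring-closing metathesis of the vinyl ketone with the C4 vinyl group forms the seven-membered enone; the two arms are cis on the cyclohexene, the gem-dimethyl group favours closure, and the trisubstituted silyl enol ether does not take part.

Step 11
Reactants: 20 bicyclic enone
Product: 21 (1R)-allylic alcohol
Conditions: (S)-1-methyl-3,3-diphenyltetrahydro-1H,3H-pyrrolo[1,2-c][1,3,2]oxazaborole [(S)-Me-CBS, 0.5 equiv], catecholborane, toluene, −78 °C; MeOH, then aq. NaHCO3
Reagents that add atoms: none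
Why: In this Corey–Bakshi–Shibata reduction, with the quaternary C11 as the large and the ring alkene as the small substituent, the (S)-catalyst should deliver hydride to the face that gives the (1R)-alcohol (O1 on the face of O6), and catecholborane at −78 °C leaves the silyl enol ether and the mesylate untouched.

Step 12
Reactants: 21 allylic alcohol; 22 tert-butyldimethylsilyl trifluoromethanesulfonate
Product: 23 O1 tert-butyldimethylsilyl ether
Conditions: 2,6-lutidine, CH2Cl2, −78 to 0 °C
Reagents that add atoms: tert-butyldimethylsilyl trifluoromethanesulfonate, CC(C)(C)[Si](C)(C)OS(=O)(=O)C(F)(F)F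
Why: Silylation under non-basic conditions never forms the O1 alkoxide, which could fragment the 1,3-hydroxy mesylate by cleavage of C1–C11 (Grob fragmentation), and the bulky ether later steers osmium tetroxide.

Step 13
Reactants: 23 silyl enol ether
Product: 24 cyclohexenone (C8 ketone; C9=C10)
Conditions: Pd(OAc)2 (1.2 equiv), MeCN, 40 °C
Reagents that add atoms: none
Why: In this Saegusa–Ito oxidation the enol ether from the cycloaddition gives a palladium enolate (divalent palladium) bound at C9, whose only β-hydrogens are on C10, so the enone can form only as C9=C10 and C7 is left as the sole sp3 α-carbon.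

Step 14
Reactants: 24 cyclohexenone mesylate
Product: 26 tricyclic enone (cyclobutane closed; O1 silyl ether; C2=C3; C8 ketone; C9=C10), via lithium enolate 25 (not isolated)
Conditions: LiN(iPr)2 (1.05 equiv), THF, −78 °C; then DMPU, −78 to 25 °C
Reagents that add atoms: none
Why: LiN(iPr)2 removes a proton from C7, the only sp3 α-carbon of the cross-conjugated enone, and the lithium enolate 25 displaces the C6 mesylate from the rear in an intramolecular enolate alkylation. The closest known reaction type is the base-induced cyclisation of cyclohexanones that carry a sulfonyloxy-bearing carbon on C4 of the ring (1,4 to the α-carbon), which gives bicyclo[3.1.1]heptan-2-ones, also with secondary sulfonates held in a second ring. The cyclobutane closes in the 4-exo-tet mode, and with it the ring C5–C6–C7–C8–C9–C10 and the bicyclo[3.1.1]heptane are complete. C6 is set by inversion of the mesylate centre made in step 8, and C7 can only take the configuration in which it bridges C4 and C6 on the face of the cis-fused bicycle that already carries C7 and C10. The step needs α′- over γ-deprotonation (kinetic base at −78 °C; the C5 hydrogen is tertiary and hindered), C- over O-alkylation (lithium counter-ion in THF; the oxygen cannot reach the rear of C6) and substitution over elimination (no base is left once the enolate has formed, and C11 has no hydrogen); the mesylate is anti to C7 because the Felkin–Anh aldol placed O6 on the face of C5–H.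

Step 15
Reactants: 26 tricyclic enone; 27 methyllithium
Product: 29 C10-methyl ketone, via lithium enolate 28 (not isolated)
Conditions: Me2CuLi (from MeLi and CuI), Et2O, −78 to −20 °C; aq. NH4Cl
Reagents that add atoms: methyllithium, [Li]C (used as lithium dimethylcuprate, [Li+].C[Cu-]C)
Why: In this cuprate conjugate addition methyl should enter C10 from the face of the C6 bridge, which turns only a hydrogen towards the enone, and not from the face of the C4 bridge with its syn methyl, as with 6,6-dimethylbicyclo[3.1.1]hept-3-en-2-ones; this places the methyl on the C6 side as in the target.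

Step 16
Reactants: 29 C10-methyl ketone; 30 N-methylmorpholine N-oxide
Product: 31 C2,C3-cis-diol (O1 silyl ether)
Conditions: OsO4 (5 mol %), N-methylmorpholine N-oxide, acetone/H2O, rt; aq. Na2S2O3
Reagents that add atoms: osmium tetroxide, O=[Os](=O)(=O)=O; N-methylmorpholine N-oxide, C[N+]1([O-])CCOCC1; water, O
Why: Osmium tetroxide dihydroxylation is suprafacial, which gives the cis-2,3-diol, and the reagent should add to the face of C2=C3 opposite the bulky allylic silyl ether on C1 (the usual anti preference with allylic ethers), which gives the 1,2-trans relation of the target.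

Step 17
Reactants: 31 diol; 32 acetic anhydride
Product: 33 O2 acetate (O1 silyl ether; O3 free)
Conditions: Ac2O (1.1 equiv), pyridine, CH2Cl2, −20 to 0 °C
Reagents that add atoms: acetic anhydride, CC(=O)OC(C)=O
Why: The C2 hydroxyl lies between two CH carbons whereas the C3 hydroxyl is neopentyl to the quaternary C4 of the cyclobutane, so a small excess of anhydride at low temperature should acylate O2 first.

Step 18
Reactants: 33 O2 acetate
Product: 34 O1,O3-diol O2 acetate
Conditions: HF·pyridine, THF, 0 °C to rt
Reagents that add atoms: none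
Why: Acidic fluoride cleaves the silyl ether without the basic conditions under which the acetate would migrate to a neighbouring hydroxyl.

Step 19
Reactants: 34 diol acetate; 35 angelic acid, (Z)-2-methylbut-2-enoic acid
Product: 37 CNP0197834.1 (target), via O1 monoangelate 36 (not isolated)
Conditions: angelic acid (3 equiv), 2,4,6-trichlorobenzoyl chloride, Et3N, toluene, rt; then 34, 80 °C (no DMAP)
Reagents that add atoms: angelic acid, C/C=C(/C)C(=O)O
Why: Yamaguchi esterification through the mixed 2,4,6-trichlorobenzoic anhydride acylates hindered secondary alcohols, first O1 and then the more hindered O3, and leaving out DMAP avoids the conjugate-addition pathway that isomerises angelates to tiglates.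

**Compound list**

1 | 5-hydroxy-4-methylfuran-2(5H)-one | CC1=CC(=O)OC1O | starting material
2 | (+)-menthol, (1S,2R,5S)-5-methyl-2-(propan-2-yl)cyclohexan-1-ol | C[C@H]1CC[C@@H]([C@H](C1)O)C(C)C | starting material
3 | (5S)-4-methyl-5-[(1S,2R,5S)-menthyloxy]furan-2(5H)-one | C[C@H]1CC[C@@H]([C@H](C1)O[C@H]2OC(=O)C=C2C)C(C)C | intermediate
4 | but-3-en-2-one | CC(=O)C=C | starting material
5 | triisopropylsilyl trifluoromethanesulfonate | CC(C)[Si](OS(=O)(=O)C(F)(F)F)(C(C)C)C(C)C | starting material
6 | 2-(triisopropylsilyloxy)buta-1,3-diene | C=CC(=C)O[Si](C(C)C)(C(C)C)C(C)C | intermediate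
7 | (3S)-3-menthyloxy-3a-methyl-5-(triisopropylsilyloxy)-3a,4,7,7a-tetrahydro-2-benzofuran-1(3H)-one, cis-fused; 3a-methyl (C4), 7a-H (C5) and menthyloxy on one face; C1 of the lactone is C6, C3 is the acetal carbon | C[C@H]1CC[C@@H]([C@H](C1)O[C@H]2OC(=O)[C@@H]3CC=C(O[Si](C(C)C)(C(C)C)C(C)C)C[C@]23C)C(C)C | intermediate
8 | N,O-dimethylhydroxylamine | CNOC | starting material
9 | ring-opened menthyl hemiacetal, formed as its aluminium alkoxide: C6 Weinreb amide, C3 as CH(OH)(O-menthyl) | C[C@H]1CC[C@@H]([C@H](C1)O[C@@H](O)[C@@]2(C)CC(O[Si](C(C)C)(C(C)C)C(C)C)=CC[C@H]2C(=O)N(C)OC)C(C)C | intermediate (not isolated)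
10 | 6-formyl-N-methoxy-N,6-dimethyl-4-(triisopropylsilyloxy)cyclohex-3-ene-1-carboxamide, formyl (C3) and carboxamide (C6) cis | O=C[C@@]1(C)CC(O[Si](C(C)C)(C(C)C)C(C)C)=CC[C@H]1C(=O)N(C)OC | intermediate
11 | methyltriphenylphosphonium bromide | C[P+](c1ccccc1)(c1ccccc1)c1ccccc1.[Br-] | starting material
12 | 6-ethenyl-N-methoxy-N,6-dimethyl-4-(triisopropylsilyloxy)cyclohex-3-ene-1-carboxamide, ethenyl and carboxamide cis | C=C[C@@]1(C)CC(O[Si](C(C)C)(C(C)C)C(C)C)=CC[C@H]1C(=O)N(C)OC | intermediate
13 | 6-ethenyl-6-methyl-4-(triisopropylsilyloxy)cyclohex-3-ene-1-carbaldehyde, ethenyl and formyl cis | C=C[C@@]1(C)CC(O[Si](C(C)C)(C(C)C)C(C)C)=CC[C@H]1C=O | intermediate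
14 | 4-methylpent-1-en-3-one | C=CC(=O)C(C)C | starting material
15 | trimethylsilyl trifluoromethanesulfonate | C[Si](C)(C)OS(=O)(=O)C(F)(F)F | starting material
16 | 4-methyl-3-(trimethylsilyloxy)penta-1,3-diene | C=CC(O[Si](C)(C)C)=C(C)C | intermediate
17 | (5S)-5-[6-ethenyl-6-methyl-4-(triisopropylsilyloxy)cyclohex-3-en-1-yl]-5-hydroxy-4,4-dimethylpent-1-en-3-one (C5 of the chain is C6 of the target; Felkin–Anh configuration) | C=C[C@@]1(C)CC(O[Si](C(C)C)(C(C)C)C(C)C)=CC[C@H]1[C@H](O)C(C)(C)C(=O)C=C | intermediate
18 | methanesulfonyl chloride | CS(=O)(=O)Cl | starting material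
19 | C6 methanesulfonate of 17 | C=C[C@@]1(C)CC(O[Si](C(C)C)(C(C)C)C(C)C)=CC[C@H]1[C@H](OS(C)(=O)=O)C(C)(C)C(=O)C=C | intermediate
20 | cis-fused 6–7 bicycle (target labels): ring A with C1 ketone, C2=C3, C11 gem-dimethyl and (6S)-mesylate; ring C4–C5–C10–C9–C8–C7 with C4 methyl and C8 triisopropylsilyl enol ether (C8=C9); C4 methyl, C5–H and C6–OMs on one face | O=C1C=C[C@@]2(C)CC(O[Si](C(C)C)(C(C)C)C(C)C)=CC[C@H]2[C@H](OS(C)(=O)=O)C1(C)C | intermediate
21 | (1R)-allylic alcohol of 20 (O1 on the face of O6) | O[C@@H]1C=C[C@@]2(C)CC(O[Si](C(C)C)(C(C)C)C(C)C)=CC[C@H]2[C@H](OS(C)(=O)=O)C1(C)C | intermediate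
22 | tert-butyldimethylsilyl trifluoromethanesulfonate | CC(C)(C)[Si](C)(C)OS(=O)(=O)C(F)(F)F | starting material
23 | O1 tert-butyldimethylsilyl ether of 21 | CC(C)(C)[Si](C)(C)O[C@@H]1C=C[C@@]2(C)CC(O[Si](C(C)C)(C(C)C)C(C)C)=CC[C@H]2[C@H](OS(C)(=O)=O)C1(C)C | intermediate
24 | cyclohexenone from 23: C8 ketone, C9=C10, C7 methylene; ring A unchanged (O1 silyl ether, C2=C3, C6 mesylate) | CC(C)(C)[Si](C)(C)O[C@@H]1C=C[C@@]2(C)CC(=O)C=C[C@H]2[C@H](OS(C)(=O)=O)C1(C)C | intermediate
25 | lithium α′-enolate of 24 (C7=C8–OLi) | CC(C)(C)[Si](C)(C)O[C@@H]1C=C[C@@]2(C)C=C([O-])C=C[C@H]2[C@H](OS(C)(=O)=O)C1(C)C.[Li+] | intermediate (not isolated)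
26 | tricyclic enone (target labels): cyclobutane C4–C5–C6–C7 closed; C8 ketone; C9=C10; ring A with (1R)-silyl ether, C2=C3 and C11 gem-dimethyl; C4 methyl syn, C6–H syn | CC(C)(C)[Si](C)(C)O[C@@H]1C=C[C@]2(C)[C@@H]3[C@@H]([C@H]2C(=O)C=C3)C1(C)C | intermediate
27 | methyllithium | [Li]C | starting material
28 | lithium enolate of 29 (C8–OLi, C8=C9) | CC(C)(C)[Si](C)(C)O[C@@H]1C=C[C@]2(C)[C@@H]3[C@@H]([C@H]2C([O-])=C[C@H]3C)C1(C)C.[Li+] | intermediate (not isolated)
29 | C10-methyl ketone (methyl on the C6 side; O1 silyl ether; C2=C3) | CC(C)(C)[Si](C)(C)O[C@@H]1C=C[C@]2(C)[C@@H]3[C@@H]([C@H]2C(=O)C[C@H]3C)C1(C)C | intermediate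
30 | N-methylmorpholine N-oxide | C[N+]1([O-])CCOCC1 | starting material
31 | C2,C3-cis-diol, both hydroxyls trans to the O1 silyl ether | CC(C)(C)[Si](C)(C)O[C@@H]1[C@@H](O)[C@@H](O)[C@]2(C)[C@@H]3[C@@H]([C@H]2C(=O)C[C@H]3C)C1(C)C | intermediate
32 | acetic anhydride | CC(=O)OC(C)=O | starting material
33 | O2 acetate of 31 (O1 silyl ether, O3 free) | CC(C)(C)[Si](C)(C)O[C@@H]1[C@@H](OC(C)=O)[C@@H](O)[C@]2(C)[C@@H]3[C@@H]([C@H]2C(=O)C[C@H]3C)C1(C)C | intermediate
34 | O1,O3-diol O2 acetate | O[C@@H]1[C@@H](OC(C)=O)[C@@H](O)[C@]2(C)[C@@H]3[C@@H]([C@H]2C(=O)C[C@H]3C)C1(C)C | intermediate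
35 | angelic acid, (Z)-2-methylbut-2-enoic acid | C/C=C(/C)C(=O)O | starting material
36 | O1 angelate O2 acetate, O3 free | C/C=C(/C)C(=O)O[C@@H]1[C@@H](OC(C)=O)[C@@H](O)[C@]2(C)[C@@H]3[C@@H]([C@H]2C(=O)C[C@H]3C)C1(C)C | intermediate (not isolated)
37 | CNP0197834.1 (O1 and O3 angelates, O2 acetate, C8 ketone) | C/C=C(/C)C(=O)O[C@@H]1[C@@H](OC(C)=O)[C@@H](OC(=O)/C(C)=C\C)[C@]2(C)[C@@H]3[C@@H]([C@H]2C(=O)C[C@H]3C)C1(C)C | target

Total step count: 19. Longest linear sequence: 17 steps (steps 1, 3 to 6 and 8 to 19).

**Steps most likely to fail**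

Step 14 (closure of the cyclobutane). Displacement at the neopentyl C6 mesylate inside the fused bicycle may be too slow, so that elimination towards C5 or O-alkylation of the enolate takes over. The four-membered ring would then be closed before ring A, where the side chain can rotate freely into the rear-side alignment. Setting out from 19, Corey–Bakshi–Shibata reduction of the acyclic vinyl ketone would give the (1R)-allylic alcohol F1, and silylation of F1 with tBuMe2SiOTf and 2,6-lutidine would give the silyl ether F2. Saegusa–Ito oxidation of F2 with Pd(OAc)2 would give the cyclohexenone F3, and LiN(iPr)2 would convert F3 into the bicyclo[3.1.1]hept-3-en-2-one F4, which carries the C4 vinyl group and the C6 side chain. Ring-closing metathesis of F4 with the second-generation Grubbs catalyst would form C2=C3 and return to the route at 26.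

Step 3 (Diels–Alder reaction). The β-methyl butenolide may be too poor a dienophile, so that the diene decomposes or oligomerises before it adds. Setting out from 3, the butenolide would be combined at 20 to 60 °C with the far more reactive 1-(dimethylamino)-3-(tert-butyldimethylsilyloxy)buta-1,3-diene to give the amino silyl enol ether adduct F5, and dilute HCl would convert F5 into the enone lactone F6 with loss of dimethylamine and the silyl group. Conjugate reduction of F6 with K[HB(sBu)3] and trapping of the C8–C9 enolate with iPr3SiOTf would return to the route at 7.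

Step 11 (reduction at C1). The oxazaborolidine may not distinguish the quaternary carbon from the ring alkene, which would give poor facial selectivity. C1 would then be relayed from C6. Setting out from 17, ring-closing metathesis with the second-generation Grubbs catalyst would give the β-hydroxy cycloheptenone F7, and Narasaka–Prasad reduction of F7 (Et2BOMe, NaBH4) would give the cis-1,3-diol F8. Silylation of the less hindered allylic hydroxyl of F8 with tBuMe2SiCl and imidazole would give the O1 silyl ether F9, and mesylation of the remaining C6 hydroxyl of F9 would return to the route at 23.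

**Further compounds**

F1 | step 14 | (1R)-allylic alcohol of the acyclic mesylate 19 | C=C[C@@]1(C)CC(O[Si](C(C)C)(C(C)C)C(C)C)=CC[C@H]1[C@H](OS(C)(=O)=O)C(C)(C)[C@H](O)C=C
F2 | step 14 | O1 tert-butyldimethylsilyl ether of F1 | C=C[C@@]1(C)CC(O[Si](C(C)C)(C(C)C)C(C)C)=CC[C@H]1[C@H](OS(C)(=O)=O)C(C)(C)[C@H](O[Si](C)(C)C(C)(C)C)C=C
F3 | step 14 | cyclohexenone of F2 (C8 ketone, C9=C10) | C=C[C@@]1(C)CC(=O)C=C[C@H]1[C@H](OS(C)(=O)=O)C(C)(C)[C@H](O[Si](C)(C)C(C)(C)C)C=C
F4 | step 14 | bicyclo[3.1.1]hept-3-en-2-one with C4 methyl and vinyl and the C6 side chain CMe2–CH(OSitBuMe2)–CH=CH2 | C=C[C@]1(C)[C@@H]2[C@@H]([C@H]1C(=O)C=C2)C(C)(C)[C@H](O[Si](C)(C)C(C)(C)C)C=C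
F5 | step 3 | cycloadduct of 3 with the amino silyloxy diene (C10 dimethylamino, either epimer; C8 tert-butyldimethylsilyl enol ether) | C[C@H]1CC[C@@H]([C@H](C1)O[C@H]2OC(=O)[C@@H]3C(N(C)C)C=C(O[Si](C)(C)C(C)(C)C)C[C@]23C)C(C)C
F6 | step 3 | enone lactone acetal (C8 ketone, C9=C10) | C[C@H]1CC[C@@H]([C@H](C1)O[C@H]2OC(=O)[C@@H]3C=CC(=O)C[C@]23C)C(C)C
F7 | step 11 | β-hydroxy cycloheptenone (ring A closed; C1 ketone; C6 hydroxyl) | O=C1C=C[C@@]2(C)CC(O[Si](C(C)C)(C(C)C)C(C)C)=CC[C@H]2[C@H](O)C1(C)C
F8 | step 11 | cis-1,3-diol (C1 and C6 hydroxyls) | O[C@@H]1C=C[C@@]2(C)CC(O[Si](C(C)C)(C(C)C)C(C)C)=CC[C@H]2[C@H](O)C1(C)C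
F9 | step 11 | O1 tert-butyldimethylsilyl ether of F8 (C6 hydroxyl free) | CC(C)(C)[Si](C)(C)O[C@@H]1C=C[C@@]2(C)CC(O[Si](C(C)C)(C(C)C)C(C)C)=CC[C@H]2[C@H](O)C1(C)C
A1 | direct plan | silyl-protected 8-methylenebicyclo[3.1.1]heptan-6-one from the ketene cycloaddition (C6 ketone; C4 with methyl and CH2OSi(iPr)3; C10 methyl) | CC(C)[Si](OC[C@]2(C)[C@@H]3C(=O)[C@H]2C(=C)C[C@H]3C)(C(C)C)C(C)C
A2 | direct plan | keto-dialdehyde (C2 and C3 formyl groups; C8 ketone; O1 4-methoxybenzyl ether) | O=C[C@]2(C)[C@@H]3[C@@H]([C@H]2C(=O)C[C@H]3C)C(C)(C)[C@H](OCc4ccc(OC)cc4)C=O
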